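The pitfall in this flask was the ratio 1.10: I read it as an excess of reagent over solid substrate, called the substrate the limiting reagent, as one does at the bench, and expected target to climb towards the whole charge.

| setting | oak | flask |
|---|---|---|
| solid substrate | 1 M | 1.0 M |
| reagent | 1.1 M | 1.10 M |
| remark | the very flask that is asked about, followed so far |  |
| time |  | 8.0 d |

oak run (percent of the solid substrate charged)

| time / d | target / % | solid substrate / % |
|---|---|---|
| 0.500 | 7.7 | 55.6 |
| 1.25 | 17.2 | 31.4 |
| 3.00 | 24.7 | 13.9 |
| 6.00 | 22.4 | 10.8 |

(each reading ± 1 percentage point)

- a species is counted by the solid substrate in it: one side product counts as two
- given per volume of solution although it is solid: solid substrate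
- removed target is counted in
- candidate steps: solid substrate <-> dissolved substrate; dissolved substrate + reagent -> target; dissolved substrate + target -> side product; 2 reagent -> self-condensation product
- at the start none of the solid substrate is in solution
- additions bring no volume worth counting

* target, in percent of the solid substrate first charged, at 8.0 d
* the remedy with the largest gain of target, or "none" below 2 percentage points (summer / midnight / dusk / none)
* target present, with what was taken out counted in, in percent of the solid substrate first charged, after summer
* target present, with what was taken out counted in, in percent of the solid substrate first charged, after midnight

- summer: at 8.0 d add reagent, 50.0% of the amount charged, then wait 8.0 d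
- midnight: at 8.0 d take out 90% of the target then present, then wait 8.0 d
- dusk: change nothing and wait 8.0 d more

I tested that rule in powers of ten on the oak run, which is this same flask followed so far. Had reagent gone to target and nowhere else, [reagent] at 3.00 d would have stood at 0.853 M, a fall of 0.110 decades. But the rate of target making, taken between readings, went from 0.127 M d⁻¹ to 0.0429 M d⁻¹, a fall of 0.471 decades, more than the rule allowed. Meanwhile the substrate that was neither solid nor target rose from 51.4% to 61.4%. That was the border of the rule, so I took reagent to be leaving by self-condensation.

I therefore counted by reagent, with the reagent yield, molar target over molar reagent charged, read from the latest reading as 20.4%. The readings showed target no longer rising, so I committed to about 22.4% at 8.0 d. Summer adds 0.550 M of reagent, which at that yield gains 11 percentage points, above the 2 points margin, giving 33.4%. Midnight and dusk add no reagent, so I chose summer.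

The forecast gave 20.5%, summer with 28%, and 23% after midnight, holding that “reagent starvation is the limit”.

The flask gave 22.6% at 8.0 d, a reagent yield of 20.6%. Summer reached 43.0%, so its dose yielded 37.0%, more than I had carried, and midnight reached 22.2%.

    solid substrate ⇌ dissolved substrate, rate k1*(cs1 - [dissolved substrate]) while solid is left; crystals form when [dissolved substrate] > cs1 (solubility = 0.600 M, k = 0.0950 h⁻¹)
    dissolved substrate + reagent → target (k = 0.0550 M⁻¹ h⁻¹)
    dissolved substrate + target → side product (k = 0.00210 M⁻¹ h⁻¹)
    2 reagent → self-condensation product (k = 0.0670 M⁻¹ h⁻¹)

At 8.00 d target was made, each step taken net, at 0.0539 of the rate at which it was used up, less than one. Reagent then stood at 0.0421% of its charge and dissolved substrate at 59.7%. For a neighbour flask with 2.5 M of solid substrate and the same reagent, the reagent yield gives 8.96% of the solid charged; the computed neighbour flask gave 9.05%.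

The runs were generated by integration with made-up constants; noise was put on by code.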